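**Retrosynthetic overview**
1. Rings: A = methoxy ring and C = chlorohydroxy ring of the phenanthrene (B between them), D = chlorophenol ring on C6, E = phenol ring on C4.
2. Target 18 ← Z-alkene macrocycle 16 ← dialdehyde 14: the D–E bridge C–C bond joins the two formyl carbons, one made nucleophilic as its N–H hydrazone (N2 and water leave), and this closes the 12-membered ring.
3. 14 ← phenanthrene 5 by two biaryl couplings: ring D bromide 7 at C6 (through the boronate of 5), then a ring E boronate at C4 after phenol-directed iodination.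
4. 5 ← Mallory photocyclization of stilbene 4 ← Wittig reaction of 1 and 2.
5. Order of ring formation: ring B first (phenanthrene), then the two aryl–aryl bonds, then the macrocycle.

Assumption: the SMILES has no stereodescriptor and no stereocentre, so the route makes the constitution shown; if the twisted 12-membered ring is configurationally stable it forms as the racemate. Phenanthrene locants of 5 are kept for all later compounds.

Step 1
Reactants: 1 4-bromo-3-methoxybenzyl bromide; 2 3-chloro-4-hydroxybenzaldehyde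
Product: 4 4-[2-(4-bromo-3-methoxyphenyl)ethenyl]-2-chlorophenol (E/Z mixture), via phosphonium bromide 3 (not isolated)
Conditions: PPh3, toluene, 110 °C; then 2, KOtBu (2.3 equiv), THF, 0 °C to rt
Reagents that add atoms: none
Why: Wittig olefination of the semi-stabilised ylide from 3; the extra base carries the phenol as its phenoxide, and the E/Z ratio does not matter because the isomers interconvert under the light of step 2.

Step 2
Reactants: 4 4-[2-(4-bromo-3-methoxyphenyl)ethenyl]-2-chlorophenol
Product: 5 6-bromo-2-chloro-7-methoxyphenanthren-3-ol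
Conditions: hν (medium-pressure Hg lamp, Pyrex), I2 (1.1 equiv), methyloxirane (50 equiv), toluene (2 mM), Ar, rt
Reagents that add atoms: none
Why: Mallory oxidative photocyclization (Katz conditions): the Z isomer undergoes 6π electrocyclization and I2 aromatises the dihydrophenanthrene; closure para to OMe on ring A and at the ring C carbon remote from Cl keeps both groups out of the bay, so 5 is expected as the major regioisomer and the bay isomers are removed by chromatography.

Step 3
Reactants: 6 2-chloro-5-hydroxybenzaldehyde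
Product: 7 2-bromo-6-chloro-3-hydroxybenzaldehyde
Conditions: Br2 (1.05 equiv), NaOAc (2 equiv), AcOH, rt
Reagents that add atoms: bromine, BrBr
Why: electrophilic aromatic bromination ortho to OH; the para position carries Cl and, as with isovanillin, the carbon between OH and CHO is attacked rather than the one para to CHO.

Step 4
Reactants: 5 6-bromo-2-chloro-7-methoxyphenanthren-3-ol; 7 2-bromo-6-chloro-3-hydroxybenzaldehyde
Product: 9 6-chloro-2-(2-chloro-3-hydroxy-7-methoxyphenanthren-6-yl)-3-hydroxybenzaldehyde, via pinacol boronate 8 (not isolated)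
Conditions: B2pin2 (1.05 equiv), Pd(dppf)Cl2 (5 mol%), KOAc, 1,4-dioxane, 90 °C; then 7, Pd(OAc)2 (5 mol%), SPhos (10 mol%), aq K3PO4, 80 °C
Reagents that add atoms: none
Why: Miyaura borylation then Suzuki–Miyaura coupling in one pot; each C–Br bond reacts well before any C–Cl bond, free phenols and the aldehyde are tolerated, and SPhos copes with the tri-ortho-substituted axis.

Step 5
Reactants: 9 6-chloro-2-(2-chloro-3-hydroxy-7-methoxyphenanthren-6-yl)-3-hydroxybenzaldehyde
Product: 10 6-chloro-2-(2-chloro-3-hydroxy-4-iodo-7-methoxyphenanthren-6-yl)-3-hydroxybenzaldehyde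
Conditions: NIS (1.0 equiv), MeCN, −10 °C to rt
Reagents that add atoms: N-iodosuccinimide, O=C1CCC(=O)N1I
Why: electrophilic aromatic iodination; C4 is the only free carbon ortho to the phenanthrol OH and is the naphthol-type alpha position, far more reactive than the formyl-deactivated ring D phenol or the anisole ring.

Step 6
Reactants: 10 6-chloro-2-(2-chloro-3-hydroxy-4-iodo-7-methoxyphenanthren-6-yl)-3-hydroxybenzaldehyde; 11 3-bromo-4-hydroxybenzaldehyde
Product: 13 6-chloro-2-[2-chloro-4-(5-formyl-2-hydroxyphenyl)-3-hydroxy-7-methoxyphenanthren-6-yl]-3-hydroxybenzaldehyde, via pinacol boronate 12 (not isolated)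
Conditions: 11 (2 equiv), B2pin2 (1.9 equiv), Pd(dppf)Cl2 (5 mol%), KOAc, 1,4-dioxane, 90 °C; then 10, Pd(OAc)2 (10 mol%), SPhos (20 mol%), aq K3PO4, 95 °C
Reagents that add atoms: none
Why: Miyaura borylation of 11 then Suzuki–Miyaura coupling; the C–I bond undergoes oxidative addition far faster than the C–Cl bonds, and SPhos is suited to the hindered bay position.

Step 7
Reactants: 13 6-chloro-2-[2-chloro-4-(5-formyl-2-hydroxyphenyl)-3-hydroxy-7-methoxyphenanthren-6-yl]-3-hydroxybenzaldehyde
Product: 14 tris(methoxymethyl) ether of 13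
Conditions: MOMCl (4.5 equiv), i-Pr2NEt (6 equiv), CH2Cl2, 0 to 40 °C
Reagents that add atoms: chloromethyl methyl ether, COCCl
Why: O-alkylation of the three phenols (acetal ether formation) removes the acidic protons and keeps the ring E aldehyde electrophilic for step 8; the acetals come off with acid at the end without touching ArOMe or ArCl.

Step 8
Reactants: 14 tris(methoxymethyl) ether of 13
Product: 16 Z-alkene macrocycle (tris-MOM ether of the target with CH=CH in place of CH2CH2), via monohydrazone 15 (not isolated)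
Conditions: N2H4·H2O (1.0 equiv), THF (2 mM), rt, 1 h; then [Ru(p-cymene)Cl2]2 (5 mol%), Me2PCH2CH2PMe2 (10 mol%), KOtBu (0.5 equiv), 80 °C, 24 h
Reagents that add atoms: none
Why: Proposed new method: the hydrazone carbon of 15 acts as a benzyl carbanion equivalent (reversed polarity of a formyl carbon) that, on ruthenium after N–H deprotonation, adds through a six-membered transition state to the second formyl group held about 4 Å away on the rigid phenanthrene, and base-induced loss of N2 and hydroxide (Wolff–Kishner-type E1cB) gives the alkene, which the 12-membered ring allows only as Z; either monohydrazone regioisomer gives the same alkene and hydrazone exchange should feed unreacted and doubly condensed material back; the closest known reaction type is the ruthenium-catalysed, hydrazine-mediated carbonyl–carbonyl reductive olefination, known between two molecules and for common ring sizes.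

Step 9
Reactants: 16 Z-alkene macrocycle
Product: 18 target CNP0310669.0, via tris-MOM bibenzyl macrocycle 17 (not isolated)
Conditions: TsNHNH2 (10 equiv), NaOAc (12 equiv), DME/H2O, 85 °C; then 6 M HCl, MeOH, 55 °C
Reagents that add atoms: none
Why: diimide reduction transfers H2 syn to the strained Z-alkene and leaves both C–Cl bonds intact (unlike H2 over Pd), then acid-catalysed acetal cleavage frees the three phenols while the methyl ether stays; no stereocentre is formed.

**Compound list**
1 | 4-bromo-3-methoxybenzyl bromide | COc1cc(CBr)ccc1Br | starting material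
2 | 3-chloro-4-hydroxybenzaldehyde | O=Cc1ccc(O)c(Cl)c1 | starting material
3 | (4-bromo-3-methoxybenzyl)triphenylphosphonium bromide | COc1cc(C[P+](c2ccccc2)(c2ccccc2)c2ccccc2)ccc1Br.[Br-] | intermediate
4 | 4-[2-(4-bromo-3-methoxyphenyl)ethenyl]-2-chlorophenol, E/Z mixture | COc1cc(C=Cc2ccc(O)c(Cl)c2)ccc1Br | intermediate
5 | 6-bromo-2-chloro-7-methoxyphenanthren-3-ol | COc1cc2ccc3cc(Cl)c(O)cc3c2cc1Br | intermediate
6 | 2-chloro-5-hydroxybenzaldehyde | O=Cc1cc(O)ccc1Cl | starting material
7 | 2-bromo-6-chloro-3-hydroxybenzaldehyde | O=Cc1c(Br)c(O)ccc1Cl | intermediate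
8 | 2-chloro-7-methoxy-6-(4,4,5,5-tetramethyl-1,3,2-dioxaborolan-2-yl)phenanthren-3-ol | COc1cc2ccc3cc(Cl)c(O)cc3c2cc1B1OC(C)(C)C(C)(C)O1 | intermediate
9 | 6-chloro-2-(2-chloro-3-hydroxy-7-methoxyphenanthren-6-yl)-3-hydroxybenzaldehyde | COc1cc2ccc3cc(Cl)c(O)cc3c2cc1-c1c(O)ccc(Cl)c1C=O | intermediate
10 | 6-chloro-2-(2-chloro-3-hydroxy-4-iodo-7-methoxyphenanthren-6-yl)-3-hydroxybenzaldehyde | COc1cc2ccc3cc(Cl)c(O)c(I)c3c2cc1-c1c(O)ccc(Cl)c1C=O | intermediate
11 | 3-bromo-4-hydroxybenzaldehyde | O=Cc1ccc(O)c(Br)c1 | starting material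
12 | 4-hydroxy-3-(4,4,5,5-tetramethyl-1,3,2-dioxaborolan-2-yl)benzaldehyde | O=Cc1ccc(O)c(B2OC(C)(C)C(C)(C)O2)c1 | intermediate
13 | 6-chloro-2-[2-chloro-4-(5-formyl-2-hydroxyphenyl)-3-hydroxy-7-methoxyphenanthren-6-yl]-3-hydroxybenzaldehyde | COc1cc2ccc3cc(Cl)c(O)c(-c4cc(C=O)ccc4O)c3c2cc1-c1c(O)ccc(Cl)c1C=O | intermediate
14 | tris(methoxymethyl) ether of 13 (all three phenols as OCH2OCH3) | COc1cc2ccc3cc(Cl)c(OCOC)c(-c4cc(C=O)ccc4OCOC)c3c2cc1-c1c(OCOC)ccc(Cl)c1C=O | intermediate
15 | mono-(E)-hydrazone of 14 at the ring E formyl group | COc1cc2ccc3cc(Cl)c(OCOC)c(-c4cc(/C=N/N)ccc4OCOC)c3c2cc1-c1c(OCOC)ccc(Cl)c1C=O | intermediate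
16 | Z-alkene macrocycle: tris(methoxymethyl) ether of the target with a Z-CH=CH bridge between rings D and E | COc1cc2ccc3cc(Cl)c(OCOC)c4c3c2cc1-c1c(OCOC)ccc(Cl)c1/C=C\c1ccc(OCOC)c-4c1 | intermediate
17 | tris(methoxymethyl) ether of the target (CH2CH2 bridge) | COc1cc2ccc3cc(Cl)c(OCOC)c4c3c2cc1-c1c(OCOC)ccc(Cl)c1CCc1ccc(OCOC)c-4c1 | intermediate
18 | CNP0310669.0 | COc1cc2ccc3cc(Cl)c(O)c4c3c2cc1-c1c(O)ccc(Cl)c1CCc1ccc(O)c-4c1 | target

**Count and risks**
Total steps: 9. Longest linear sequence: 8 (steps 1, 2, 4, 5, 6, 7, 8, 9); step 3 is a one-step branch.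

Most likely to fail, first: step 8 (ring closure). The risks are double condensation with hydrazine, a cyclic azine, or simple Wolff–Kishner reduction of one formyl group. The fallback sets out from 14 and comes back at 16. It is an intramolecular McMurry coupling with low-valent titanium made from TiCl3(DME)1.5 and Zn–Cu couple in refluxing DME under syringe-pump dilution; the two formyl groups are joined through a titanium pinacolate that is deoxygenated to the same Z-alkene. It makes no new compound (entry F0).

Second: step 6 (coupling at the bay carbon C4 next to a phenoxide). The risks are loss of iodine without coupling and protodeboronation of 12. The fallback sets out from 10 and comes back at 14, so step 7 is not needed. It couples ethers instead of phenoxides. 10 is etherified with MOMCl and i-Pr2NEt to 6-chloro-2-[2-chloro-4-iodo-7-methoxy-3-(methoxymethoxy)phenanthren-6-yl]-3-(methoxymethoxy)benzaldehyde F6. Separately 11 is etherified to 3-bromo-4-(methoxymethoxy)benzaldehyde F7 and borylated (B2pin2, Pd(dppf)Cl2, KOAc) to 4-(methoxymethoxy)-3-(4,4,5,5-tetramethyl-1,3,2-dioxaborolan-2-yl)benzaldehyde F8, which is isolated. Suzuki coupling of F6 with F8 (Pd(OAc)2, SPhos, K3PO4, toluene/H2O, 100 °C) gives 14.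

Third: step 2 (photocyclization). The risks are closure next to Cl on ring C and damage to the free phenol. The fallback sets out from 1 (through 3) and comes back at 10. It leaves the ring C chlorine out until the ring system is built. Wittig reaction of 3 with bought 4-hydroxybenzaldehyde (O=Cc1ccc(O)cc1) gives 4-[2-(4-bromo-3-methoxyphenyl)ethenyl]phenol F1. Its phenol ring is symmetric, so the same I2/hν closure gives only 6-bromo-7-methoxyphenanthren-3-ol F2 on that side. Borylation to 7-methoxy-6-(4,4,5,5-tetramethyl-1,3,2-dioxaborolan-2-yl)phenanthren-3-ol F3 and coupling with 7 as in step 4 give 6-chloro-3-hydroxy-2-(3-hydroxy-7-methoxyphenanthren-6-yl)benzaldehyde F4. NIS gives 6-chloro-3-hydroxy-2-(3-hydroxy-4-iodo-7-methoxyphenanthren-6-yl)benzaldehyde F5. NCS in MeCN at 40 °C then chlorinates C2, the only free carbon ortho to the phenanthrol OH, and this is 10.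

**Further compounds**
F1 | step 2 | 4-[2-(4-bromo-3-methoxyphenyl)ethenyl]phenol, E/Z mixture | COc1cc(C=Cc2ccc(O)cc2)ccc1Br
F2 | step 2 | 6-bromo-7-methoxyphenanthren-3-ol | COc1cc2ccc3ccc(O)cc3c2cc1Br
F3 | step 2 | 7-methoxy-6-(4,4,5,5-tetramethyl-1,3,2-dioxaborolan-2-yl)phenanthren-3-ol | COc1cc2ccc3ccc(O)cc3c2cc1B1OC(C)(C)C(C)(C)O1
F4 | step 2 | 6-chloro-3-hydroxy-2-(3-hydroxy-7-methoxyphenanthren-6-yl)benzaldehyde | COc1cc2ccc3ccc(O)cc3c2cc1-c1c(O)ccc(Cl)c1C=O
F5 | step 2 | 6-chloro-3-hydroxy-2-(3-hydroxy-4-iodo-7-methoxyphenanthren-6-yl)benzaldehyde | COc1cc2ccc3ccc(O)c(I)c3c2cc1-c1c(O)ccc(Cl)c1C=O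
F6 | step 6 | 6-chloro-2-[2-chloro-4-iodo-7-methoxy-3-(methoxymethoxy)phenanthren-6-yl]-3-(methoxymethoxy)benzaldehyde | COc1cc2ccc3cc(Cl)c(OCOC)c(I)c3c2cc1-c1c(OCOC)ccc(Cl)c1C=O
F7 | step 6 | 3-bromo-4-(methoxymethoxy)benzaldehyde | COCOc1ccc(C=O)cc1Br
F8 | step 6 | 4-(methoxymethoxy)-3-(4,4,5,5-tetramethyl-1,3,2-dioxaborolan-2-yl)benzaldehyde | COCOc1ccc(C=O)cc1B1OC(C)(C)C(C)(C)O1
F0 | step 8 | none | none
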